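Start at late times: suppose the flask has turned its charge into the products read, J, Z, D, E and G, and ask what part of them is Z.

| setting | eta | flask |
|---|---|---|
| X | 0.050 M | 0.050 M |
| L | 0.013 M | 0.0250 M |
| remark | run made earlier |  |
| time |  | 2.0 d |

eta run (percent of the X and L together charged)

| time / h | J / % | Z / % | X / % | D / % | E / % | G / % |
|---|---|---|---|---|---|---|
| 1.33 | 0 | 3 | 73 | 3 | 0 | 0 |
| 3.00 | 0 | 8 | 57 | 6 | 0 | 3 |
| 4.00 | 1 | 9 | 53 | 0 | 1 | 5 |
| 6.00 | 1 | 13 | 48 | 0 | 0 | 6 |
| 8.00 | 3 | 15 | 39 | 6 | 2 | 7 |
| 10.0 | 1 | 23 | 30 | 5 | 5 | 2 |

(scatter of a reading: 2 percentage points)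

- where most of what was charged as X and L together, at 2.0 d is found (G / Z / D / X / E / J)
- the largest share itself, whichever of these holds it, in percent of the X and L together charged

- in percentages every species weighs as the X in it: one D counts as two
- a reading or a percentage of X is of its free form alone

Pool the eta readings: Z over the products read gives 0.555. Call this Z's share of the products, the selectivity, and treat it as a reading. It exceeds the rest, so expect Z to hold most.

For the bound from above, put the whole charge of the flask into products. For the bound from below, ask how fast they come. In eta the products stood at 36.0% after 10.0 h, which means a first-order clock of 0.0446 /h. Lend that clock to the flask, though it was read with less L. It looks slow: read late in eta, the products came at 0.0558 /h, faster than that mean. Both ends of the bracket are estimates and carry the scatter of the readings.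

| Bound | Products, of the charge | Z |
|---|---|---|
| Above | 100% | 55.5% |
| Below | 88.3% | 49.0% |

The forecast says Z at 35%, on the ground that “Z takes about 45% of the X lost”, which puts it below my bracket.

The flask gives Z at 52.3%, inside the bracket. At 2.00 d it still holds X at 2.75%, L at 1.82% and Q, never read, at 4.44%, and the products hold 91.0%. Z's share of the products, as read in eta, turns that into 50.5% of Z, less than the flask holds.

    X ⇌ L (K = 0.970, k = 0.101 /h)
    X → G (k = 0.0204 /h)
    L → Z (k = 0.101 /h)
    L ⇌ Q (K = 2.60, k = 0.0484 /h)
    Q → J (k = 0.0392 /h)
    X + G → D (k = 2.09 /M/h)
    G ⇌ E (K = 2.23, k = 0.0747 /h)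

Now read the same flask at 30 h: the clock gives 73.8% in products, so Z's share puts the lower end at 40.9%. The computed flask at that time holds Z at 46.5%, more than that estimate.

Readings and results are calculated for an exercise; noise was put on by code.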